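Hours per decade of X is the number we need before deciding whether midnight and dawn stay as set or get more time.

| setting | south-east | north | north-east | midnight | dawn |
|---|---|---|---|---|---|
| X | 0.60 M | 1.8 M | 1.5 M | 1.5 M | 0.50 M |
| E | 38 mM | 38 mM | 19 mM | 38 mM | 20 mM |
| remark | run made earlier | run made earlier | run made earlier |  |  |
| time |  |  |  | 4.0 h | 4.0 h |

- south-east (time / h: Z / %, X / %): 0.333: 0, 65; 1.00: 10, 28; 2.00: 16, 10; 3.00: 19, 2
- north (time / h: Z / %, X / %): 0.667: 8, 42; 1.33: 14, 19; 2.00: 19, 7; 3.00: 19, 5
- north-east (time / h: Z / %, X / %): 0.333: 4, 66; 1.00: 10, 29; 2.00: 16, 10; 3.00: 19, 2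

(scatter of a reading: 1.5 percentage points)

* which of the two ends with the higher amount of Z, in percent of the X charged ("neither" if they lie within 2 percentage points) (midnight / dawn / neither)
* Z at the end, in percent of the X charged, midnight
* Z at the end, in percent of the X charged, dawn

- a reading or a percentage of Z counts all its forms, free or not
- a reading of X is of its free form alone

1. The south-east run reads X at 10% of its charge at 2.00 h, so by this reading one decade has gone by then. The decade time, the hours in which free X falls by a factor of 10, reads 2.00 h.
2. The north-east run, with half the E of the south-east run and cX at 1.5 M, reads X at the same 10%. The north run reads X at 7% at that time, with a scatter of 1.5 percentage points on each reading. We therefore use one decade time for both new flasks.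
3. The set 4.0 h holds 2.00 decades, which by this reckoning leaves X at 1.00%.
4. At 3.00 h the south-east run has made Z from 19.4% of the X used, a reading of the selectivity. By this reckoning the X left at 4.0 h is worth about 0.19 points of Z, less than the scatter. So we keep the time and charges as set.
5. Our own reckoning gives Z at 19.2% in both flasks, so neither leads.

The forecast differs from this: 20% for midnight, 20% for dawn, neither ahead, “with no clear sign of Z decaying”.

Midnight gives 20.4% and dawn 20.5%, so the answer is neither. Both lie above our 19.2%. At 4.00 h, midnight holds free X at 1.6% and dawn at 1.2%, against the 1.00% that 2.00 decades gave. Left until 40.0 h, dawn's Z stands at 21.0%, a gain below the margin of 2 points.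

    X → G (k = 6.90 × 10⁻⁵ s⁻¹)
    X + Z ⇌ J, settled at all times (K = 1.50 M⁻¹)
    E + G → E + Z (k = 0.0430 M⁻¹ s⁻¹)
    X → L (k = 2.60 × 10⁻⁴ s⁻¹)

Midnight read at 1.0 h is 0.500 decades in, which gives X at 31.6%. The computed flask holds free X at 28%, with Z at 12.5%.

Readings and results come from a simulation with made-up constants.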